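Ring A (C1 CO2H, C2 heptyl, C4 OMe, C6 O-aryl) is disconnected across C1–C6 and C2–C3. Its C3–C6 edge, with the C4 methoxy and C6 aryloxy oxygens, is carried by a 6-aryloxy-4-methoxy-2-pyrone, and its C1–C2 edge by benzyl dec-2-ynoate. One thermal Diels–Alder/CO2 extrusion forms both bonds and delivers ring A as a finished benzoate, with the carboxyl set between the heptyl chain and a diaryl ether oxygen that is already in place. The precursor is this pyrone bound through oxygen to C4′ of a complete ring B (benzyl ester, heptyl, methoxy). The C2′ hydroxyl stays free, silenced by its hydrogen bond to the ester. Hydrogenolysis of two benzyl esters finishes.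

Key step: step 12

Remark (assumption): the target has no stereocentre, axis or configurable double bond, so the SMILES defines one achiral compound and no step has to set configuration. Ring B is numbered C1′ (CO2H), C2′ (OH), C4′ (ether O), C5′ (OMe), C6′ (heptyl). Compounds 1, 10 and 15 are taken as commercial.

Step 1
Reactants: 1 5-heptylresorcinol
Product: 2 1,3-bis(benzyloxy)-5-heptylbenzene
Conditions: BnBr (2.4 equiv), K2CO3, DMF, 60 °C
Reagents that add atoms: benzyl bromide, BrCc1ccccc1
Why: Williamson etherification of both phenoxides; the benzyl ethers should survive the NBS, methoxide/copper, POCl3 and chlorite steps that follow.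

Step 2
Reactants: 2 1,3-bis(benzyloxy)-5-heptylbenzene
Product: 3 1,5-bis(benzyloxy)-2-bromo-3-heptylbenzene
Conditions: NBS (1.0 equiv), MeCN, 0 °C to rt, dark
Reagents that add atoms: N-bromosuccinimide, O=C1CCC(=O)N1Br
Why: Electrophilic aromatic bromination, which in 3,5-dialkoxy-alkylbenzenes goes para to one alkoxy group and next to the alkyl chain, not between the two ethers; one equivalent at low temperature should limit dibromination.

Step 3
Reactants: 3 1,5-bis(benzyloxy)-2-bromo-3-heptylbenzene
Product: 4 1,5-bis(benzyloxy)-3-heptyl-2-methoxybenzene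
Conditions: NaOMe (5 equiv, 25% in MeOH), CuI (15 mol %), DMF, 110 °C
Reagents that add atoms: sodium methoxide, [Na+].[O-]C
Why: Ullmann-type copper-catalysed methoxylation of an aryl bromide, a reaction used on bromides flanked by an alkyl and an alkoxy group in polymethoxytoluene chemistry; the benzyl ethers are inert to methoxide.

Step 4
Reactants: 4 1,5-bis(benzyloxy)-3-heptyl-2-methoxybenzene
Product: 6 2,4-bis(benzyloxy)-6-heptyl-5-methoxybenzaldehyde, via aryl iminium chloride 5 (not isolated)
Conditions: POCl3, DMF, 0 to 70 °C; then ice–water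
Reagents that add atoms: N,N-dimethylformamide, CN(C)C=O; water, O
Why: Vilsmeier–Haack formylation at the position para to one benzyloxy group, ortho to the other and next to the heptyl chain, which is preferred over the site between the two ethers as in 3,5-dialkoxytoluenes; the iminium salt is hydrolysed on work-up.

Step 5
Reactants: 6 2,4-bis(benzyloxy)-6-heptyl-5-methoxybenzaldehyde
Product: 7 2,4-bis(benzyloxy)-6-heptyl-5-methoxybenzoic acid
Conditions: NaClO2, NaH2PO4, 2-methyl-2-butene, t-BuOH–THF–H2O, rt
Reagents that add atoms: sodium chlorite, [Na+].[O-]Cl=O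
Why: Pinnick oxidation of the aldehyde by chlorous acid, with the alkene trapping HOCl so that the electron-rich ring is not chlorinated.

Step 6
Reactants: 7 2,4-bis(benzyloxy)-6-heptyl-5-methoxybenzoic acid
Product: 8 6-heptyl-2,4-dihydroxy-5-methoxybenzoic acid
Conditions: H2 (1 atm), 10% Pd/C, EtOAc–MeOH, rt
Reagents that add atoms: none
Why: Catalytic hydrogenolysis of both aryl benzyl ethers at room temperature, mild enough that the 2-hydroxy-6-alkylbenzoic acid should not decarboxylate.

Step 7
Reactants: 8 6-heptyl-2,4-dihydroxy-5-methoxybenzoic acid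
Product: 9 benzyl 6-heptyl-2,4-dihydroxy-5-methoxybenzoate
Conditions: BnBr (1.05 equiv), KHCO3, DMF, rt
Reagents that add atoms: benzyl bromide, BrCc1ccccc1
Why: SN2 O-alkylation of the carboxylate; hydrogen carbonate deprotonates only the acid and not the phenols, so only the ester should form.

Step 8
Reactants: 10 malonyl dichloride (2 equiv)
Product: 13 6-chloro-4-hydroxy-2H-pyran-2-one, via pyranone-3-carbonyl chloride 11 (not isolated), via pyranone-3-carboxylic acid 12 (not isolated)
Conditions: neat, rt, 5–7 d (HCl vented); then H2O, Et2O, 0 °C to rt; then 60 °C until CO2 evolution ends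
Reagents that add atoms: none
Why: Self-condensation of malonyl dichloride (C-acylation of one molecule by another, then O-acylative ring closure with loss of HCl) gives the chloropyranone acid chloride; hydrolysis and β-keto-acid-type decarboxylation then remove the C3 carbonyl group.

Step 9
Reactants: 13 6-chloro-4-hydroxy-2H-pyran-2-one
Product: 14 6-chloro-4-methoxy-2H-pyran-2-one
Conditions: Me2SO4, K2CO3, acetone, rt to 40 °C
Reagents that add atoms: dimethyl sulfate, COS(=O)(=O)OC
Why: O-methylation of the vinylogous acid; with dimethyl sulfate and carbonate, 4-hydroxy-2-pyranones are methylated mainly at the C4 oxygen, giving the 4-methoxy-2-pyranone and not the 2-methoxy-4-pyranone.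

Step 10
Reactants: 15 non-1-yne
Product: 17 benzyl dec-2-ynoate, via lithium non-1-yn-1-ide 16 (not isolated)
Conditions: n-BuLi, THF, −78 °C; then ClCO2Bn (1.3 equiv), −78 to 0 °C
Reagents that add atoms: benzyl chloroformate, O=C(Cl)OCc1ccccc1
Why: Deprotonation of the terminal alkyne and C-acylation of the acetylide by the chloroformate, with excess electrophile at low temperature to prevent a second addition.

Step 11
Reactants: 9 benzyl 6-heptyl-2,4-dihydroxy-5-methoxybenzoate; 14 6-chloro-4-methoxy-2H-pyran-2-one (1.1 equiv)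
Product: 18 benzyl 6-heptyl-2-hydroxy-5-methoxy-4-[(4-methoxy-2-oxo-2H-pyran-6-yl)oxy]benzoate
Conditions: K2CO3 (1.1 equiv), MeCN, 0 °C to rt
Reagents that add atoms: none
Why: Addition–elimination at C6 of the chloropyranone (a vinylogous acyl chloride) by the C4′ phenoxide, the only phenoxide formed by one equivalent of carbonate since the C2′ hydroxyl is chelated to the ester; because the 3-methoxyglutaconate backbone is symmetric, attack at the lactone carbonyl followed by ring opening and reclosure would lead to the same pyranone.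

Step 12
Reactants: 18 benzyl 6-heptyl-2-hydroxy-5-methoxy-4-[(4-methoxy-2-oxo-2H-pyran-6-yl)oxy]benzoate; 17 benzyl dec-2-ynoate (4 equiv)
Product: 20 benzyl 4-{2-[(benzyloxy)carbonyl]-3-heptyl-5-methoxyphenoxy}-6-heptyl-2-hydroxy-5-methoxybenzoate, via bridged lactone 19 (not isolated)
Conditions: 1,2-dichlorobenzene, 180 °C, sealed tube, Ar
Reagents that add atoms: none
Why: Normal-demand [4+2] cycloaddition of the electron-rich pyranone diene (C3=C4–C5=C6, pushed by the 4-OMe and 6-OAr donors) with the ynoate gives bridged lactone 19, which expels CO2 by retro-[4+2] so that aromatisation makes the sequence irreversible. The closest known reaction type is the thermal Diels–Alder/decarboxylation of 4-alkoxy- and 6-alkoxy-2-pyranones with alkynoates to give benzoates. Ring A is closed by intermolecular cycloaddition, both ring bonds (pyranone C3 to the alkyne β-carbon = ring A C3–C2, pyranone C6 to the α-carbon = ring A C6–C1) being made in that event. No stereocentre is created in 20; the two bridgehead centres of racemic 19 vanish with CO2. The step needs regioselectivity, which the substrate should secure because pyranone C3 is the nucleophilic diene terminus (β to the 4-methoxy group and vinylogously δ to the C6 oxygens) and pairs with the electrophilic β-carbon of the ynoate, putting heptyl at C2 and the ester at C1 next to the ether oxygen. The benzyl esters, the pyranonyl aryl ether and the chelated C2′ phenol should tolerate the temperature, and the excess of ynoate compensates for its single activating group.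

Step 13
Reactants: 20 benzyl 4-{2-[(benzyloxy)carbonyl]-3-heptyl-5-methoxyphenoxy}-6-heptyl-2-hydroxy-5-methoxybenzoate
Product: 21 4-(2-carboxy-3-heptyl-5-methoxyphenoxy)-6-heptyl-2-hydroxy-5-methoxybenzoic acid (CNP0151337.0)
Conditions: H2 (1 atm), 10% Pd/C, EtOAc, rt
Reagents that add atoms: none
Why: Hydrogenolysis of the two benzyl esters; the diaryl ether, methyl ethers and arenes are inert, and neutral room-temperature conditions should avoid decarboxylation of either acid.

Compound list
1 | 5-heptylresorcinol (5-heptylbenzene-1,3-diol) | CCCCCCCc1cc(O)cc(O)c1 | starting material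
2 | 1,3-bis(benzyloxy)-5-heptylbenzene | CCCCCCCc1cc(OCc2ccccc2)cc(OCc2ccccc2)c1 | intermediate
3 | 1,5-bis(benzyloxy)-2-bromo-3-heptylbenzene | CCCCCCCc1cc(OCc2ccccc2)cc(OCc2ccccc2)c1Br | intermediate
4 | 1,5-bis(benzyloxy)-3-heptyl-2-methoxybenzene | CCCCCCCc1cc(OCc2ccccc2)cc(OCc2ccccc2)c1OC | intermediate
5 | N-[2,4-bis(benzyloxy)-6-heptyl-5-methoxybenzylidene]-N-methylmethanaminium chloride (not isolated) | CCCCCCCc1c(C=[N+](C)C)c(OCc2ccccc2)cc(OCc2ccccc2)c1OC.[Cl-] | intermediate
6 | 2,4-bis(benzyloxy)-6-heptyl-5-methoxybenzaldehyde | CCCCCCCc1c(C=O)c(OCc2ccccc2)cc(OCc2ccccc2)c1OC | intermediate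
7 | 2,4-bis(benzyloxy)-6-heptyl-5-methoxybenzoic acid | CCCCCCCc1c(C(=O)O)c(OCc2ccccc2)cc(OCc2ccccc2)c1OC | intermediate
8 | 6-heptyl-2,4-dihydroxy-5-methoxybenzoic acid | CCCCCCCc1c(C(=O)O)c(O)cc(O)c1OC | intermediate
9 | benzyl 6-heptyl-2,4-dihydroxy-5-methoxybenzoate | CCCCCCCc1c(C(=O)OCc2ccccc2)c(O)cc(O)c1OC | intermediate
10 | malonyl dichloride | O=C(Cl)CC(=O)Cl | starting material
11 | 6-chloro-4-hydroxy-2-oxo-2H-pyran-3-carbonyl chloride (not isolated) | O=C(Cl)c1c(O)cc(Cl)oc1=O | intermediate
12 | 6-chloro-4-hydroxy-2-oxo-2H-pyran-3-carboxylic acid (not isolated) | OC(=O)c1c(O)cc(Cl)oc1=O | intermediate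
13 | 6-chloro-4-hydroxy-2H-pyran-2-one | Oc1cc(Cl)oc(=O)c1 | intermediate
14 | 6-chloro-4-methoxy-2H-pyran-2-one | COc1cc(Cl)oc(=O)c1 | intermediate
15 | non-1-yne | CCCCCCCC#C | starting material
16 | lithium non-1-yn-1-ide (not isolated) | [Li]C#CCCCCCCC | intermediate
17 | benzyl dec-2-ynoate | CCCCCCCC#CC(=O)OCc1ccccc1 | intermediate
18 | benzyl 6-heptyl-2-hydroxy-5-methoxy-4-[(4-methoxy-2-oxo-2H-pyran-6-yl)oxy]benzoate | COc1cc(=O)oc(Oc2cc(O)c(C(=O)OCc3ccccc3)c(CCCCCCC)c2OC)c1 | intermediate
19 | benzyl 1-{4-[(benzyloxy)carbonyl]-3-heptyl-5-hydroxy-2-methoxyphenoxy}-5-heptyl-8-methoxy-3-oxo-2-oxabicyclo[2.2.2]octa-5,7-diene-6-carboxylate (racemic, not isolated) | O=C1OC2(Oc3cc(O)c(C(=O)OCc4ccccc4)c(CCCCCCC)c3OC)C=C(OC)C1C(CCCCCCC)=C2C(=O)OCc1ccccc1 | intermediate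
20 | benzyl 4-{2-[(benzyloxy)carbonyl]-3-heptyl-5-methoxyphenoxy}-6-heptyl-2-hydroxy-5-methoxybenzoate | CCCCCCCc1cc(OC)cc(Oc2cc(O)c(C(=O)OCc3ccccc3)c(CCCCCCC)c2OC)c1C(=O)OCc1ccccc1 | intermediate
21 | 4-(2-carboxy-3-heptyl-5-methoxyphenoxy)-6-heptyl-2-hydroxy-5-methoxybenzoic acid | CCCCCCCc1cc(OC)cc(Oc2cc(O)c(C(=O)O)c(CCCCCCC)c2OC)c1C(=O)O | target

Total step count: 13. Longest linear sequence: 10 steps (steps 1–7, 11, 12, 13); steps 8–9 and step 10 are side branches.

Steps most likely to fail

Step 12. The cycloaddition of the internal, singly activated alkyne may be too slow, so that thermal breakdown of the pyranonyl aryl ether (acyl transfer to a phenol), polymerisation of the ynoate or leakage to the other regiochemistry overtakes it. The fallback sets out from pyranone 18 and acetylide 16 (generated from 15 as in step 10) and comes back at 21. Acetylide 16 would be formylated with DMF to lithium 1-(dimethylamino)dec-2-yn-1-olate F1, and inverse quench into aqueous NaH2PO4 would release dec-2-ynal F2, a lower-LUMO and more strongly polarised dienophile. Heating F2 with 18 in toluene at 110–130 °C should give, through the formyl-substituted bridged lactone F3 and loss of CO2, benzyl 4-(2-formyl-3-heptyl-5-methoxyphenoxy)-6-heptyl-2-hydroxy-5-methoxybenzoate F4. Pinnick oxidation would give 2-{4-[(benzyloxy)carbonyl]-3-heptyl-5-hydroxy-2-methoxyphenoxy}-6-heptyl-4-methoxybenzoic acid F5, and hydrogenolysis of its one benzyl ester would give 21.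

Step 11. The phenoxide may open the lactone instead of substituting cleanly, a second phenoxide may acylate on the product, or adventitious water may hydrolyse the chloropyranone. The fallback sets out from chloropyranone 14 and ynoate 17 and comes back at 20; it moves the ether formation behind the cycloaddition. Heating 14 with 17 (1,2-dichlorobenzene, 180 °C) should give, through the chloro-substituted bridged lactone F6 and loss of CO2, benzyl 2-chloro-6-heptyl-4-methoxybenzoate F7, with the same regiochemical control by the 4-methoxy group. Palladium-catalysed C–O coupling of F7 with phenol 9 (Pd(OAc)2, t-BuXPhos, K3PO4, toluene, 100 °C) would then give 20.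

Step 3. Oxidative addition at the electron-rich C–Br bond, flanked on both sides, may be slow, so that hydrodebromination back to 2 dominates. The fallback sets out from bromide 3 and comes back at 4. Bromine–lithium exchange (n-BuLi, THF, −78 °C) would give [2,4-bis(benzyloxy)-6-heptylphenyl]lithium F8, and B(OMe)3 would trap it as lithium [2,4-bis(benzyloxy)-6-heptylphenyl]trimethoxyborate F9. Oxidation with H2O2/NaOH would give 2,4-bis(benzyloxy)-6-heptylphenol F10, and methylation (MeI, K2CO3, DMF) would give 4.

Further compounds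
F1 | step 12 | lithium 1-(dimethylamino)dec-2-yn-1-olate | [Li+].[O-]C(N(C)C)C#CCCCCCCC
F2 | step 12 | dec-2-ynal | CCCCCCCC#CC=O
F3 | step 12 | benzyl 4-[(6-formyl-5-heptyl-8-methoxy-3-oxo-2-oxabicyclo[2.2.2]octa-5,7-dien-1-yl)oxy]-6-heptyl-2-hydroxy-5-methoxybenzoate (racemic) | O=C1OC2(Oc3cc(O)c(C(=O)OCc4ccccc4)c(CCCCCCC)c3OC)C=C(OC)C1C(CCCCCCC)=C2C=O
F4 | step 12 | benzyl 4-(2-formyl-3-heptyl-5-methoxyphenoxy)-6-heptyl-2-hydroxy-5-methoxybenzoate | CCCCCCCc1cc(OC)cc(Oc2cc(O)c(C(=O)OCc3ccccc3)c(CCCCCCC)c2OC)c1C=O
F5 | step 12 | 2-{4-[(benzyloxy)carbonyl]-3-heptyl-5-hydroxy-2-methoxyphenoxy}-6-heptyl-4-methoxybenzoic acid | CCCCCCCc1cc(OC)cc(Oc2cc(O)c(C(=O)OCc3ccccc3)c(CCCCCCC)c2OC)c1C(=O)O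
F6 | step 11 | benzyl 1-chloro-5-heptyl-8-methoxy-3-oxo-2-oxabicyclo[2.2.2]octa-5,7-diene-6-carboxylate (racemic) | O=C1OC2(Cl)C=C(OC)C1C(CCCCCCC)=C2C(=O)OCc1ccccc1
F7 | step 11 | benzyl 2-chloro-6-heptyl-4-methoxybenzoate | CCCCCCCc1cc(OC)cc(Cl)c1C(=O)OCc1ccccc1
F8 | step 3 | [2,4-bis(benzyloxy)-6-heptylphenyl]lithium | [Li]c1c(CCCCCCC)cc(OCc2ccccc2)cc1OCc1ccccc1
F9 | step 3 | lithium [2,4-bis(benzyloxy)-6-heptylphenyl]trimethoxyborate | [Li+].CO[B-](OC)(OC)c1c(CCCCCCC)cc(OCc2ccccc2)cc1OCc1ccccc1
F10 | step 3 | 2,4-bis(benzyloxy)-6-heptylphenol | Oc1c(CCCCCCC)cc(OCc2ccccc2)cc1OCc1ccccc1
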